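**Retrosynthetic overview**
- The 2′–8″ biaryl bond is made last, between two complete flavones: apigenin (nucleophile at C8) and a dearomatised form of the upper flavone (unit 1) whose ring B is a 1-hydroxy-4,4-dimethoxycyclohexa-2,5-dienyl group. Under acid this ketal is an electrophilic, polarity-reversed 4-methoxyphenyl ring, so two arene carbons that are both nucleophiles in their aromatic forms are joined.
- The quinol-ketal chromone comes from a carbonylative Sonogashira/6-endo annulation of 2-iodo-5-methoxyresorcinol, CO and 1-ethynyl-4,4-dimethoxycyclohexa-2,5-dien-1-ol (forms ring C of unit 1).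
- The ethynyl carbinol comes from HC≡CMgBr and benzoquinone mono(dimethyl ketal); the iodide from 5-methoxyresorcinol and I2.
- Ring order: ring A of unit 1 (bought) → ring C of unit 1 (step 3) → unit 2 (apigenin, bought complete) → ring B of unit 1 aromatised last, in the bond-forming step.

Assumption: the SMILES carries no stereodescriptor and the molecule has no stereocentre, so the 2′,8″-biaryl axis is treated as configurationally unspecified and no stereocontrol is needed.

**Step 1**
Reactants: 1 4,4-dimethoxycyclohexa-2,5-dien-1-one (p-benzoquinone mono(dimethyl ketal))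
Product: 2 1-ethynyl-4,4-dimethoxycyclohexa-2,5-dien-1-ol
Conditions: HC≡CMgBr (1.2 equiv), THF, −78 → 0 °C; then H2O
Reagents that add atoms: ethynylmagnesium bromide, C#C[Mg]Br
Why: Grignard 1,2-addition of an alkynyl nucleophile to the dienone carbonyl of a quinone monoketal gives the tertiary bis-allylic carbinol; the ketal survives the basic conditions and neutral quench, and no stereocentre arises because the two ring arms are identical.

**Step 2**
Reactants: 3 5-methoxybenzene-1,3-diol (5-methoxyresorcinol)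
Product: 4 2-iodo-5-methoxybenzene-1,3-diol
Conditions: I2 (1.0 equiv), NaHCO3 (1.1 equiv), H2O/THF, 0 °C → rt
Reagents that add atoms: iodine, II
Why: Electrophilic aromatic iodination of the phenoxide in water, which for resorcinols goes to the carbon between the two hydroxyls (here also para to the methoxy group), as in the standard preparation of 2-iodoresorcinol; one equivalent of I2 limits di-iodination.

**Step 3**
Reactants: 2 1-ethynyl-4,4-dimethoxycyclohexa-2,5-dien-1-ol; 4 2-iodo-5-methoxybenzene-1,3-diol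
Product: 7 5-hydroxy-2-(1-hydroxy-4,4-dimethoxycyclohexa-2,5-dien-1-yl)-7-methoxy-4H-chromen-4-one, via ynone 5 (not isolated), via enaminone 6 (not isolated)
Conditions: PdCl2(PPh3)2 (5 mol %), CO (1 atm), Et2NH, 50 °C; chromatography on Et3N-deactivated silica
Reagents that add atoms: carbon monoxide, [C-]#[O+]
Why: Carbonylative Sonogashira coupling (zerovalent palladium inserts into the C–I bond, CO insertion, alkynyl transfer, reductive elimination) gives ynone 5; Et2NH adds to it to give enaminone 6, which closes 6-endo through either of the two equivalent phenols with loss of Et2NH, so only the 5-hydroxy-7-methoxychromone can form, and the ketal and tertiary alcohol are inert to these basic, non-aqueous conditions.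

**Step 4**
Reactants: 7 5-hydroxy-2-(1-hydroxy-4,4-dimethoxycyclohexa-2,5-dien-1-yl)-7-methoxy-4H-chromen-4-one; 8 apigenin (5,7-dihydroxy-2-(4-hydroxyphenyl)-4H-chromen-4-one)
Product: 11 8-[2-(5-hydroxy-7-methoxy-4-oxo-4H-chromen-2-yl)-5-methoxyphenyl]-5,7-dihydroxy-2-(4-hydroxyphenyl)-4H-chromen-4-one, via oxocarbenium salt 9 (not isolated), via dienol ether adduct 10 (not isolated)
Conditions: C6F5CO2H (20 mol %), 4 Å MS, (CF3)2CHOH, 0 °C → rt; 7 added slowly to 8 (3 equiv)
Reagents that add atoms: none
Why: Proposed new method: acid ionises the dimethyl ketal of 7 to the cross-conjugated methoxydienyl cation 9, an electrophilic, polarity-reversed form of the normally nucleophilic 4-methoxyphenyl ring whose charge sits only on the two equivalent carbons next to the carbinol (ionisation of the carbinol itself is disfavoured by the electron-poor chromone, so no 3′-linked isomer can arise); apigenin attacks there through C8, the position para to its 5-OH and the usual site for Mannich-type electrophiles, in an SN2′ Friedel–Crafts sense to give 10, and acid-catalysed loss of water across the new C–H and the tertiary carbinol aromatises ring B with the 4′-methoxy group already in place; the closest known reaction types are the acid-promoted SN2′ coupling of quinone monoketals with electron-rich arenes in fluoroalcohols and the dearomatisation/conjugate addition/rearomatisation arylation of para-quinol derivatives; the two transient stereocentres of 10 are destroyed on aromatisation.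

**Compound list**
1 | 4,4-dimethoxycyclohexa-2,5-dien-1-one | COC1(OC)C=CC(=O)C=C1 | starting material
2 | 1-ethynyl-4,4-dimethoxycyclohexa-2,5-dien-1-ol | C#CC1(O)C=CC(OC)(OC)C=C1 | intermediate
3 | 5-methoxybenzene-1,3-diol | COc1cc(O)cc(O)c1 | starting material
4 | 2-iodo-5-methoxybenzene-1,3-diol | COc1cc(O)c(I)c(O)c1 | intermediate
5 | 1-(2,6-dihydroxy-4-methoxyphenyl)-3-(1-hydroxy-4,4-dimethoxycyclohexa-2,5-dien-1-yl)prop-2-yn-1-one (formed in situ) | COc1cc(O)c(C(=O)C#CC2(O)C=CC(OC)(OC)C=C2)c(O)c1 | intermediate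
6 | 3-(diethylamino)-1-(2,6-dihydroxy-4-methoxyphenyl)-3-(1-hydroxy-4,4-dimethoxycyclohexa-2,5-dien-1-yl)prop-2-en-1-one (formed in situ, E/Z mixture, geometry lost on ring closure) | CCN(CC)C(=CC(=O)c1c(O)cc(OC)cc1O)C1(O)C=CC(OC)(OC)C=C1 | intermediate
7 | 5-hydroxy-2-(1-hydroxy-4,4-dimethoxycyclohexa-2,5-dien-1-yl)-7-methoxy-4H-chromen-4-one | COc1cc(O)c2c(=O)cc(C3(O)C=CC(OC)(OC)C=C3)oc2c1 | intermediate
8 | apigenin, 5,7-dihydroxy-2-(4-hydroxyphenyl)-4H-chromen-4-one | O=c1cc(-c2ccc(O)cc2)oc2cc(O)cc(O)c12 | starting material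
9 | [4-hydroxy-4-(5-hydroxy-7-methoxy-4-oxo-4H-chromen-2-yl)cyclohexa-2,5-dien-1-ylidene](methyl)oxonium pentafluorobenzoate (formed in situ) | C[O+]=C1C=CC(O)(c2cc(=O)c3c(O)cc(OC)cc3o2)C=C1.[O-]C(=O)c1c(F)c(F)c(F)c(F)c1F | intermediate
10 | 8-[6-hydroxy-6-(5-hydroxy-7-methoxy-4-oxo-4H-chromen-2-yl)-3-methoxycyclohexa-2,4-dien-1-yl]-5,7-dihydroxy-2-(4-hydroxyphenyl)-4H-chromen-4-one (formed in situ, racemic mixture of diastereomers) | COC1=CC(c2c(O)cc(O)c3c(=O)cc(-c4ccc(O)cc4)oc23)C(O)(c2cc(=O)c3c(O)cc(OC)cc3o2)C=C1 | intermediate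
11 | 8-[2-(5-hydroxy-7-methoxy-4-oxo-4H-chromen-2-yl)-5-methoxyphenyl]-5,7-dihydroxy-2-(4-hydroxyphenyl)-4H-chromen-4-one | COc1ccc(-c2cc(=O)c3c(O)cc(OC)cc3o2)c(-c2c(O)cc(O)c3c(=O)cc(-c4ccc(O)cc4)oc23)c1 | target

**Totals**
Total step count: 4. Longest linear sequence: 3 (steps 1, 3, 4 or steps 2, 3, 4).

**Three steps most likely to fail**

Step 4 (biaryl-forming arylation). The risks are:
- C6 rather than C8 attack on apigenin.
- Self-arylation of ring A of 7, or over-arylation of the product; this is why 7 is added slowly to excess 8.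
- Hydrolysis of 9 by the water released, giving the quinol dienone and then the 4′-hydroxy analogue.
- Low solubility of apigenin.

Fallback, setting out from 8 and 7 and returning at 11: benzylate all three hydroxyls of 8 (BnBr, K2CO3, DMF, 80 °C) to 5,7-bis(benzyloxy)-2-[4-(benzyloxy)phenyl]-4H-chromen-4-one F1. Its 5,7-dialkoxy ring A is soluble, cannot react at oxygen, and takes carbon electrophiles at C8 because C6 is flanked by two benzyloxy groups. Couple F1 with 7 under the step 4 acid conditions to give the tri-O-benzyl ether of the target F2. Remove the benzyl groups by hydrogenolysis (H2, Pd/C, EtOAc/MeOH, rt) to reach 11.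

Step 3 (carbonylative annulation). The risks are direct, CO-free Sonogashira coupling leading to a benzofuran, 5-exo closure to an aurone, or poor turnover with the electron-rich, doubly ortho-substituted iodide.

Fallback, setting out from 2 and returning at 11:
- Convert 2 into its dilithio derivative (n-BuLi, 2.1 equiv, THF, −78 °C) and add it to commercial 2-hydroxy-4,6-dimethoxybenzaldehyde (pre-deprotonated with LiN(SiMe3)2). This gives racemic 1-[3-hydroxy-3-(2-hydroxy-4,6-dimethoxyphenyl)prop-1-yn-1-yl]-4,4-dimethoxycyclohexa-2,5-dien-1-ol F3.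
- Oxidise the benzylic propargylic alcohol with MnO2 (CH2Cl2, rt) to 1-(2-hydroxy-4,6-dimethoxyphenyl)-3-(1-hydroxy-4,4-dimethoxycyclohexa-2,5-dien-1-yl)prop-2-yn-1-one F4.
- Close the pyranone ring with Et2NH in EtOH to 2-(1-hydroxy-4,4-dimethoxycyclohexa-2,5-dien-1-yl)-5,7-dimethoxy-4H-chromen-4-one F5.
- Couple F5 with 8 exactly as in step 4 to give the 5-O-methyl ether of the target, 8-[2-(5,7-dimethoxy-4-oxo-4H-chromen-2-yl)-5-methoxyphenyl]-5,7-dihydroxy-2-(4-hydroxyphenyl)-4H-chromen-4-one F6.
- Cleave only the methoxy group peri to the carbonyl by chelation-controlled demethylation (BCl3, CH2Cl2, −78 → 0 °C) to reach 11.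

Step 2 (iodination). The risk is iodination at C4 (between OH and OMe), or di-iodination, instead of the C2 position.

Fallback, setting out from 3 and returning at 4: protect both phenols (MOMCl, i-Pr2NEt, CH2Cl2) to 1-methoxy-3,5-bis(methoxymethoxy)benzene F7. Lithiate the position between the two MOM ethers by directed ortho-metalation (n-BuLi, THF, 0 °C) and quench with I2 to give 2-iodo-5-methoxy-1,3-bis(methoxymethoxy)benzene F8. Remove the MOM groups (HCl, MeOH, rt) to reach 4 with the iodine position fixed by the metalation.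

**Further compounds**
F1 | step 4 | 5,7-bis(benzyloxy)-2-[4-(benzyloxy)phenyl]-4H-chromen-4-one | O=c1cc(-c2ccc(OCc3ccccc3)cc2)oc2cc(OCc3ccccc3)cc(OCc3ccccc3)c12
F2 | step 4 | 5,7-bis(benzyloxy)-2-[4-(benzyloxy)phenyl]-8-[2-(5-hydroxy-7-methoxy-4-oxo-4H-chromen-2-yl)-5-methoxyphenyl]-4H-chromen-4-one | COc1ccc(-c2cc(=O)c3c(O)cc(OC)cc3o2)c(-c2c(OCc3ccccc3)cc(OCc3ccccc3)c3c(=O)cc(-c4ccc(OCc5ccccc5)cc4)oc23)c1
F3 | step 3 | 1-[3-hydroxy-3-(2-hydroxy-4,6-dimethoxyphenyl)prop-1-yn-1-yl]-4,4-dimethoxycyclohexa-2,5-dien-1-ol (racemic) | COc1cc(O)c(C(O)C#CC2(O)C=CC(OC)(OC)C=C2)c(OC)c1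
F4 | step 3 | 1-(2-hydroxy-4,6-dimethoxyphenyl)-3-(1-hydroxy-4,4-dimethoxycyclohexa-2,5-dien-1-yl)prop-2-yn-1-one | COc1cc(O)c(C(=O)C#CC2(O)C=CC(OC)(OC)C=C2)c(OC)c1
F5 | step 3 | 2-(1-hydroxy-4,4-dimethoxycyclohexa-2,5-dien-1-yl)-5,7-dimethoxy-4H-chromen-4-one | COc1cc(OC)c2c(=O)cc(C3(O)C=CC(OC)(OC)C=C3)oc2c1
F6 | step 3 | 8-[2-(5,7-dimethoxy-4-oxo-4H-chromen-2-yl)-5-methoxyphenyl]-5,7-dihydroxy-2-(4-hydroxyphenyl)-4H-chromen-4-one | COc1ccc(-c2cc(=O)c3c(OC)cc(OC)cc3o2)c(-c2c(O)cc(O)c3c(=O)cc(-c4ccc(O)cc4)oc23)c1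
F7 | step 2 | 1-methoxy-3,5-bis(methoxymethoxy)benzene | COCOc1cc(OC)cc(OCOC)c1
F8 | step 2 | 2-iodo-5-methoxy-1,3-bis(methoxymethoxy)benzene | COCOc1cc(OC)cc(OCOC)c1I
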